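**Plan**
1. Retrosynthesis: C13–Cl/C11–OH go back to the α-methylene lactone (epoxide, chloride); the C8 angelate is cut; the C6–C7 bond and the lactone C–O bond are cut together (intramolecular chromium-mediated allylation); C7=C11 comes from a Morita–Baylis–Hillman unit and C8–C9 from an anti-selective hydroxyallylation of a C9 aldehyde.
2. The furanone O1–C10(Me)–C1(=O)–C2=C3 is not closed as a five-membered ring: quaternary C10 carries ring oxygen, methyl and C9 and sits next to the C1 ketone, which is the pattern left by an acyl shift in an epoxy ketone.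
3. It is therefore made from the six-membered vinylogous ester O1–C10(Me)=C9–C1(=O)–C2–C3 (a 6-methyl-2,3-dihydro-4H-pyran-4-one): epoxidation of C9=C10 and a 1,2-shift of C1 from C9 to C10 contract the ring, create C10 and expel C9 as the aldehyde used for chain growth.
4. Forward order: crotylation, aldehyde, pyranone (aldol/cyclocondensation), ring contraction, C8–C9, furanone by dehydrogenation, acrylate unit, then the ten-membered ring and γ-lactone in one closure, then angelate and chlorohydrin.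
5. Stereochemistry: C4/C5 from Brown crotylboration; temporary C3 by Felkin–Anh aldol, relayed to C10 in the ring contraction and erased afterwards; C8/C9 by reagent-controlled allylboration; C6/C7 in the ring closure (relayed from C8); C11 by epoxidation anti to the C8 substituent.

Key step: step 6

Remark: position labels C1–C15 and O1 follow germacranolide numbering of the target; TBS = tert-butyldimethylsilyl, TES = triethylsilyl, PMB = 4-methoxybenzyl, Ipc = isopinocampheyl; aldehyde 1 and the (−)-Ipc boranes derived from (+)-α-pinene are taken as commercial.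

Step 1
Reactants: 1 2-[(4-methoxybenzyl)oxy]acetaldehyde
Product: 3 (2S,3S)-1-(PMBO)-3-methylpent-4-en-2-ol, via borinate ester 2 (not isolated)
Conditions: (E)-but-2-ene, KOtBu, n-BuLi, THF, −78 → −45 °C; (−)-B-methoxydiisopinocampheylborane, −78 °C; BF3·OEt2; then 1, −78 °C; NaOH, H2O2, 0 °C → rt
Reagents that add atoms: (E)-but-2-ene C/C=C/C
Why: Brown crotylboration, in which the (E)-crotylborane reacts through a closed chair (Zimmerman–Traxler) transition state to give the C4/C5 anti relationship and the Ipc ligands from (+)-α-pinene should direct the allyl unit to the Si face of the aldehyde, which fixes C5 and with it C4.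

Step 2
Reactants: 3 (2S,3S)-1-(PMBO)-3-methylpent-4-en-2-ol
Product: 4 (2S,3S)-2-(TBSO)-1-(PMBO)-3-methylpent-4-ene
Conditions: TBSCl, imidazole, DMF, rt
Reagents that add atoms: tert-butyldimethylsilyl chloride CC(C)(C)[Si](C)(C)Cl
Why: standard silylation of a secondary alcohol, giving an ether that survives every step up to the final deprotection.

Step 3
Reactants: 4 (2S,3S)-2-(TBSO)-1-(PMBO)-3-methylpent-4-ene
Product: 5 (2R,3S)-3-(TBSO)-4-(PMBO)-2-methylbutanal
Conditions: OsO4 (2 mol %), NaIO4, 2,6-lutidine, dioxane/H2O, rt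
Reagents that add atoms: sodium periodate [Na+].[O-]I(=O)(=O)=O
Why: Lemieux–Johnson cleavage of the terminal alkene, with lutidine as buffer so that the α-methyl aldehyde (C4) is not epimerised and the electron-rich arene is left alone.

Step 4
Reactants: 6 pentane-2,4-dione
Product: 7 (3Z)-2,4-bis(trimethylsilyloxy)penta-1,3-diene
Conditions: Me3SiOTf (2.2 equiv), Et3N, Et2O, 0 °C
Reagents that add atoms: trimethylsilyl triflate C[Si](C)(C)OS(=O)(=O)C(F)(F)F
Why: double enol silylation of a 1,3-diketone with a silyl triflate and an amine gives the bis(silyl) dienol ether, a masked diketone dianion that reacts at its terminal CH2.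

Step 5
Reactants: 5 (2R,3S)-3-(TBSO)-4-(PMBO)-2-methylbutanal; 7 (3Z)-2,4-bis(trimethylsilyloxy)penta-1,3-diene
Product: 9 (2R)-2-[(2S,3S)-3-(TBSO)-4-(PMBO)butan-2-yl]-6-methyl-2,3-dihydro-4H-pyran-4-one, via hydroxy diketone 8 (not isolated)
Conditions: BF3·OEt2, CH2Cl2, −78 °C; aqueous NaHCO3 work-up; then p-TsOH·H2O (5 mol %), 4 Å molecular sieves, CH2Cl2, rt
Reagents that add atoms: none
Why: Mukaiyama aldol addition of the diene terminus (C2) under Felkin–Anh control, reinforced by 1,3-anti induction from the β-silyloxy group, sets the temporary C3 carbinol syn to the C4 methyl; acid then closes the pyranone by attack of the C3 hydroxyl on the C10 carbonyl and loss of water (aldol/cyclocondensation route to dihydropyranones).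

Step 6
Reactants: 9 (2R)-2-[(2S,3S)-3-(TBSO)-4-(PMBO)butan-2-yl]-6-methyl-2,3-dihydro-4H-pyran-4-one
Product: 11 (2S,5R)-5-[(2S,3S)-3-(TBSO)-4-(PMBO)butan-2-yl]-2-methyl-3-oxooxolane-2-carbaldehyde, via epoxy ketone 10 (not isolated)
Conditions: dimethyldioxirane (1.2 equiv, acetone), CH2Cl2, −40 → 0 °C; evaporation of acetone at 0 °C; then BF3·OEt2 (0.3 equiv), CH2Cl2, −78 °C
Reagents that add atoms: dimethyldioxirane CC1(C)OO1
Why: Proposed new method: dimethyldioxirane transfers oxygen to the C9=C10 enol-ether bond of the vinylogous ester (concerted syn closure of the oxirane) on the face anti to the pseudo-equatorial C3 side chain, and BF3 then breaks the C10–O bond of epoxy ketone 10, because C10 is tertiary and carries the ring oxygen O1 (oxocarbenium character) while C9 is deactivated by the C1 carbonyl. The acyl carbon C1 migrates from C9 to C10 in a semipinacol-type 1,2-shift through a three-centre bridged transition state, so the six-membered ring O1–C10–C9–C1–C2–C3 contracts to the five-membered ring O1–C10–C1–C2–C3 by a shift and not by an exo or endo closure, and C9 leaves the ring as the formyl group. The closest known reaction type is the Lewis-acid rearrangement of carbocyclic α,β-epoxy ketones to ring-contracted β-keto aldehydes (isophorone oxide to 2-formyl-2,4,4-trimethylcyclopentanone); the ring oxygen at the migration terminus should only add driving force. C10 becomes the quaternary stereocentre: migration anti to the breaking C10–O bond (inversion, as in the carbocyclic cases) should place the methyl group cis to the C3 side chain, so the temporary C3 centre of step 5 controls C10 and is erased in step 9. The step needs acyl migration in preference to hydride migration, which the high migratory aptitude of acyl groups toward a stabilised cationic terminus at −78 °C should secure, and it needs acetone to be removed before the Lewis acid is added so that the opened epoxide is not trapped as an acetonide.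

Step 7
Reactants: 11 (2S,5R)-5-[(2S,3S)-3-(TBSO)-4-(PMBO)butan-2-yl]-2-methyl-3-oxooxolane-2-carbaldehyde
Product: 13 (2S,5R)-2-[(1S,2S)-1,2-dihydroxybut-3-en-1-yl]-5-[(2S,3S)-3-(TBSO)-4-(PMBO)butan-2-yl]-2-methyloxolan-3-one, via boron adduct 12 (not isolated)
Conditions: (−)-Ipc2BH, allenylboronic acid pinacol ester, Et2O, −25 °C; then 11, −78 °C; then H2O2, NaHCO3, THF/H2O, 0 °C
Reagents that add atoms: allenylboronic acid pinacol ester C=C=CB1OC(C)(C)C(C)(C)O1; hydrogen peroxide OO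
Why: anti-selective hydroxyallylation with an (E)-γ-borylallyl-diisopinocampheylborane, in which the chair transition state of the E reagent gives the C8/C9 anti (erythro) pair, the Ipc ligands should direct attack to the Si face of the aldehyde (9S) in preference to the hindered ketone, and buffered oxidation replaces boron at C8 by hydroxyl with retention without retro-aldol cleavage.

Step 8
Reactants: 13 (2S,5R)-2-[(1S,2S)-1,2-dihydroxybut-3-en-1-yl]-5-[(2S,3S)-3-(TBSO)-4-(PMBO)butan-2-yl]-2-methyloxolan-3-one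
Product: 14 (2S,5R)-2-[(1S,2S)-1-hydroxy-2-(TESO)but-3-en-1-yl]-5-[(2S,3S)-3-(TBSO)-4-(PMBO)butan-2-yl]-2-methyloxolan-3-one
Conditions: TESCl (1.05 equiv), imidazole, CH2Cl2, −40 °C
Reagents that add atoms: triethylsilyl chloride CC[Si](Cl)(CC)CC
Why: selective silylation of the less hindered allylic C8 hydroxyl; the C9 hydroxyl is neopentylic (next to quaternary C10) and hydrogen-bonded to the C1 ketone.

Step 9
Reactants: 14 (2S,5R)-2-[(1S,2S)-1-hydroxy-2-(TESO)but-3-en-1-yl]-5-[(2S,3S)-3-(TBSO)-4-(PMBO)butan-2-yl]-2-methyloxolan-3-one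
Product: 16 (2S)-2-[(1S,2S)-1-(TBSO)-2-(TESO)but-3-en-1-yl]-5-[(2R,3S)-3-(TBSO)-4-(PMBO)butan-2-yl]-2-methylfuran-3(2H)-one, via silyl enol ether 15 (not isolated)
Conditions: TBSOTf (2.6 equiv), Et3N, CH2Cl2, −78 → 0 °C; filtration through basic alumina; then Pd(OAc)2 (1.1 equiv), MeCN, rt
Reagents that add atoms: tert-butyldimethylsilyl triflate CC(C)(C)[Si](C)(C)OS(=O)(=O)C(F)(F)F
Why: the silyl triflate caps the C9 hydroxyl and converts the ketone into its only possible enol ether (C1=C2, since C10 is quaternary), and Saegusa–Ito oxidation with divalent palladium then removes the C3 hydrogen by β-hydride elimination to give the 3(2H)-furanone, which erases the temporary C3 centre and leaves a ring without enolisable positions.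

Step 10
Reactants: 16 (2S)-2-[(1S,2S)-1-(TBSO)-2-(TESO)but-3-en-1-yl]-5-[(2R,3S)-3-(TBSO)-4-(PMBO)butan-2-yl]-2-methylfuran-3(2H)-one
Product: 17 (2R,3S)-3-(TBSO)-3-{(2S)-5-[(2R,3S)-3-(TBSO)-4-(PMBO)butan-2-yl]-2-methyl-3-oxo-2,3-dihydrofuran-2-yl}-2-(TESO)propanal
Conditions: OsO4 (2 mol %), NaIO4, 2,6-lutidine, dioxane/H2O, rt
Reagents that add atoms: sodium periodate [Na+].[O-]I(=O)(=O)=O
Why: Lemieux–Johnson cleavage, in which osmylation should choose the monosubstituted terminal alkene over the trisubstituted push–pull alkene of the furanone, so that C7 is unmasked as the aldehyde.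

Step 11
Reactants: 17 (2R,3S)-3-(TBSO)-3-{(2S)-5-[(2R,3S)-3-(TBSO)-4-(PMBO)butan-2-yl]-2-methyl-3-oxo-2,3-dihydrofuran-2-yl}-2-(TESO)propanal
Product: 18 methyl (4S,5S)-5-(TBSO)-5-{(2S)-5-[(2R,3S)-3-(TBSO)-4-(PMBO)butan-2-yl]-2-methyl-3-oxo-2,3-dihydrofuran-2-yl}-3-hydroxy-2-methylidene-4-(TESO)pentanoate (both C3 epimers)
Conditions: methyl acrylate (10 equiv), DABCO (1 equiv), MeOH (cat.), rt
Reagents that add atoms: methyl acrylate C=CC(=O)OC
Why: Morita–Baylis–Hillman reaction of an activated α-silyloxy aldehyde brings in C11, C12 and C13; the new carbinol centre at C7 need not be controlled because it becomes sp2 in step 12.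

Step 12
Reactants: 18 methyl (4S,5S)-5-(TBSO)-5-{furanonyl}-3-hydroxy-2-methylidene-4-(TESO)pentanoate
Product: 19 methyl (2Z,4S,5S)-2-(bromomethyl)-5-(TBSO)-5-{(2S)-5-[(2R,3S)-3-(TBSO)-4-(PMBO)butan-2-yl]-2-methyl-3-oxo-2,3-dihydrofuran-2-yl}-4-(TESO)pent-2-enoate
Conditions: NBS, Me2S, CH2Cl2, −20 → 0 °C
Reagents that add atoms: N-bromosuccinimide BrN1C(=O)CCC1=O
Why: Corey–Kim-type activation of the allylic alcohol and SN2′ attack of bromide give the transposed, thermodynamically preferred (Z)-2-(bromomethyl)enoate under conditions too mild to cleave the silyl ethers.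

Step 13
Reactants: 19 methyl (2Z,4S,5S)-2-(bromomethyl)-5-(TBSO)-5-{furanonyl}-4-(TESO)pent-2-enoate (C6-O-PMB)
Product: 20 methyl (2Z,4S,5S)-2-(bromomethyl)-5-(TBSO)-5-{(2S)-5-[(2R,3S)-3-(TBSO)-4-hydroxybutan-2-yl]-2-methyl-3-oxo-2,3-dihydrofuran-2-yl}-4-(TESO)pent-2-enoate
Conditions: DDQ, CH2Cl2/pH 7 buffer, 0 °C
Reagents that add atoms: none
Why: oxidative cleavage of the PMB ether by hydride abstraction leaves the silyl ethers, the allylic bromide and the furanone untouched.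

Step 14
Reactants: 20 C6 alcohol
Product: 21 methyl (2Z,4S,5S)-2-(bromomethyl)-5-(TBSO)-5-{(2S)-5-[(2R,3S)-3-(TBSO)-4-oxobutan-2-yl]-2-methyl-3-oxo-2,3-dihydrofuran-2-yl}-4-(TESO)pent-2-enoate
Conditions: Dess–Martin periodinane, NaHCO3, CH2Cl2, 0 °C → rt
Reagents that add atoms: none
Why: buffered Dess–Martin oxidation gives the α-silyloxy aldehyde without epimerisation at C5 and without touching the allylic bromide.

Step 15
Reactants: 21 aldehyde allylic bromide
Product: 23 (4R,5S,6S,7S,8S,9S,10S)-5,9-bis(TBSO)-8-(TESO)-1-oxo-3,10-epoxygermacra-2,11(13)-dien-12,6-olide, via hydroxy ester 22 (not isolated)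
Conditions: CrCl2 (8 equiv), degassed THF, rt, syringe-pump addition of 21 (final 0.002 M)
Reagents that add atoms: none
Why: intramolecular Nozaki–Hiyama–Kishi-type allylation in which the equilibrating allylchromium (trivalent chromium) attacks the C6 aldehyde through C7 in a chair transition state (anti adduct, hence the trans-lactone after loss of methanol), with the C7 face anti to the bulky C9 side of the C8 stereocentre in its allylic-strain-minimised conformer, and the rigid furanone and high dilution favouring closure of the ten-membered ring.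

Step 16
Reactants: 23 8-O-TES lactone
Product: 24 (4R,5S,6S,7R,8S,9S,10S)-5,9-bis(TBSO)-8-hydroxy-1-oxo-3,10-epoxygermacra-2,11(13)-dien-12,6-olide
Conditions: PPTS, MeOH/CH2Cl2, 0 °C
Reagents that add atoms: none
Why: acid methanolysis cleaves the triethylsilyl ether far faster than the two secondary TBS ethers, freeing only the C8 hydroxyl.

Step 17
Reactants: 24 C8 alcohol
Product: 25 (4R,5S,6S,7S,8S,9S,10S)-8-(angeloyloxy)-5,9-bis(TBSO)-1-oxo-3,10-epoxygermacra-2,11(13)-dien-12,6-olide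
Conditions: angelic acid, 2,4,6-trichlorobenzoyl chloride, Et3N, toluene, rt; then 24, 75 °C
Reagents that add atoms: angelic acid C/C=C(/C)C(=O)O
Why: Yamaguchi-type esterification through the mixed anhydride without a nucleophilic catalyst, which should acylate the only free hydroxyl without Z to E isomerisation of the angelate.

Step 18
Reactants: 25 angelate α-methylene lactone
Product: 26 (4R,5S,6S,7S,8S,9S,10S,11R)-8-(angeloyloxy)-5,9-bis(TBSO)-11,13-epoxy-1-oxo-3,10-epoxygermacr-2-en-12,6-olide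
Conditions: t-BuOOH, DBU, CH2Cl2, 0 °C
Reagents that add atoms: tert-butyl hydroperoxide CC(C)(C)OO
Why: Weitz–Scheffer (nucleophilic) epoxidation of the α-methylene lactone, the best Michael acceptor present, in which the lactone enolate closes onto oxygen from the face anti to the C8 substituent on C7 and so places the epoxide oxygen syn to H7, as C11 requires.

Step 19
Reactants: 26 spiro-epoxy lactone
Product: 27 (4R,5S,6S,7S,8S,9S,10S,11S)-8-(angeloyloxy)-5,9-bis(TBSO)-13-chloro-11-hydroxy-1-oxo-3,10-epoxygermacr-2-en-12,6-olide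
Conditions: HCl (1.5 equiv, 4 M in dioxane), CH2Cl2, −20 °C
Reagents that add atoms: hydrogen chloride Cl
Why: acid-promoted SN2 opening of the glycidic epoxide by chloride at the primary C13 leaves the C11–O bond and its configuration untouched and gives the tertiary alcohol.

Step 20
Reactants: 27 bis-TBS chlorohydrin
Product: 28 (4R,5S,6S,7S,8S,9S,10S,11S)-8-(angeloyloxy)-13-chloro-5,9,11-trihydroxy-1-oxo-3,10-epoxygermacr-2-en-12,6-olide (CNP0340393.2)
Conditions: HF·pyridine, pyridine, THF, 0 °C → rt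
Reagents that add atoms: none
Why: acidic fluoride removes both TBS ethers without base, so the retro-aldol-prone C9 hydroxy ketone, the angelate, the lactone and the chlorohydrin should survive.

**Compound list**
1 | 2-[(4-methoxybenzyl)oxy]acetaldehyde | COc1ccc(COCC=O)cc1 | starting material
2 | (2S,3S)-1-(PMBO)-3-methylpent-4-en-2-yl diisopinocampheylborinate | COc1ccc(COC[C@@H](OB([C@@H]2C[C@@H]3C[C@@H](C3(C)C)[C@H]2C)[C@@H]2C[C@@H]3C[C@@H](C3(C)C)[C@H]2C)[C@@H](C)C=C)cc1 | intermediate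
3 | (2S,3S)-1-[(4-methoxybenzyl)oxy]-3-methylpent-4-en-2-ol | COc1ccc(COC[C@@H](O)[C@@H](C)C=C)cc1 | intermediate
4 | (2S,3S)-2-[(tert-butyldimethylsilyl)oxy]-1-[(4-methoxybenzyl)oxy]-3-methylpent-4-ene | COc1ccc(COC[C@@H](O[Si](C)(C)C(C)(C)C)[C@@H](C)C=C)cc1 | intermediate
5 | (2R,3S)-3-[(tert-butyldimethylsilyl)oxy]-4-[(4-methoxybenzyl)oxy]-2-methylbutanal | COc1ccc(COC[C@@H](O[Si](C)(C)C(C)(C)C)[C@@H](C)C=O)cc1 | intermediate
6 | pentane-2,4-dione | CC(=O)CC(C)=O | starting material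
7 | (3Z)-2,4-bis(trimethylsilyloxy)penta-1,3-diene | C=C(O[Si](C)(C)C)/C=C(/C)O[Si](C)(C)C | intermediate
8 | (6R,7S,8S)-8-(TBSO)-6-hydroxy-9-(PMBO)-7-methylnonane-2,4-dione | COc1ccc(COC[C@@H](O[Si](C)(C)C(C)(C)C)[C@@H](C)[C@H](O)CC(=O)CC(C)=O)cc1 | intermediate
9 | (2R)-2-[(2S,3S)-3-(TBSO)-4-(PMBO)butan-2-yl]-6-methyl-2,3-dihydro-4H-pyran-4-one | COc1ccc(COC[C@@H](O[Si](C)(C)C(C)(C)C)[C@@H](C)[C@H]2CC(=O)C=C(C)O2)cc1 | intermediate
10 | (1S,3R,6S)-3-[(2S,3S)-3-(TBSO)-4-(PMBO)butan-2-yl]-1-methyl-2,7-dioxabicyclo[4.1.0]heptan-5-one (epoxide oxygen trans to the side chain) | COc1ccc(COC[C@@H](O[Si](C)(C)C(C)(C)C)[C@@H](C)[C@H]2CC(=O)[C@@H]3O[C@]3(C)O2)cc1 | intermediate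
11 | (2S,5R)-5-[(2S,3S)-3-(TBSO)-4-(PMBO)butan-2-yl]-2-methyl-3-oxooxolane-2-carbaldehyde | COc1ccc(COC[C@@H](O[Si](C)(C)C(C)(C)C)[C@@H](C)[C@H]2CC(=O)[C@@](C)(O2)C=O)cc1 | intermediate
12 | allylboration adduct of 11: C9–O–B(Ipc)2 and C8–B(pinacolato), anti | COc1ccc(COC[C@@H](O[Si](C)(C)C(C)(C)C)[C@@H](C)[C@H]2CC(=O)[C@@](C)(O2)[C@@H](OB([C@@H]3C[C@@H]4C[C@@H](C4(C)C)[C@H]3C)[C@@H]3C[C@@H]4C[C@@H](C4(C)C)[C@H]3C)[C@@H](B3OC(C)(C)C(C)(C)O3)C=C)cc1 | intermediate
13 | (2S,5R)-2-[(1S,2S)-1,2-dihydroxybut-3-en-1-yl]-5-[(2S,3S)-3-(TBSO)-4-(PMBO)butan-2-yl]-2-methyloxolan-3-one | COc1ccc(COC[C@@H](O[Si](C)(C)C(C)(C)C)[C@@H](C)[C@H]2CC(=O)[C@@](C)(O2)[C@@H](O)[C@@H](O)C=C)cc1 | intermediate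
14 | (2S,5R)-2-[(1S,2S)-1-hydroxy-2-(TESO)but-3-en-1-yl]-5-[(2S,3S)-3-(TBSO)-4-(PMBO)butan-2-yl]-2-methyloxolan-3-one | COc1ccc(COC[C@@H](O[Si](C)(C)C(C)(C)C)[C@@H](C)[C@H]2CC(=O)[C@@](C)(O2)[C@@H](O)[C@@H](O[Si](CC)(CC)CC)C=C)cc1 | intermediate
15 | C9-O-TBS ether and C1-O-TBS enol ether (C1=C2) of 14 | COc1ccc(COC[C@@H](O[Si](C)(C)C(C)(C)C)[C@@H](C)[C@H]2C=C(O[Si](C)(C)C(C)(C)C)[C@@](C)(O2)[C@@H](O[Si](C)(C)C(C)(C)C)[C@@H](O[Si](CC)(CC)CC)C=C)cc1 | intermediate
16 | (2S)-2-[(1S,2S)-1-(TBSO)-2-(TESO)but-3-en-1-yl]-5-[(2R,3S)-3-(TBSO)-4-(PMBO)butan-2-yl]-2-methylfuran-3(2H)-one | COc1ccc(COC[C@@H](O[Si](C)(C)C(C)(C)C)[C@@H](C)C2=CC(=O)[C@@](C)(O2)[C@@H](O[Si](C)(C)C(C)(C)C)[C@@H](O[Si](CC)(CC)CC)C=C)cc1 | intermediate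
17 | (2R,3S)-3-(TBSO)-3-{(2S)-5-[(2R,3S)-3-(TBSO)-4-(PMBO)butan-2-yl]-2-methyl-3-oxo-2,3-dihydrofuran-2-yl}-2-(TESO)propanal | COc1ccc(COC[C@@H](O[Si](C)(C)C(C)(C)C)[C@@H](C)C2=CC(=O)[C@@](C)(O2)[C@@H](O[Si](C)(C)C(C)(C)C)[C@@H](O[Si](CC)(CC)CC)C=O)cc1 | intermediate
18 | methyl (4S,5S)-5-(TBSO)-5-{(2S)-5-[(2R,3S)-3-(TBSO)-4-(PMBO)butan-2-yl]-2-methyl-3-oxo-2,3-dihydrofuran-2-yl}-3-hydroxy-2-methylidene-4-(TESO)pentanoate (C3 epimers) | COc1ccc(COC[C@@H](O[Si](C)(C)C(C)(C)C)[C@@H](C)C2=CC(=O)[C@@](C)(O2)[C@@H](O[Si](C)(C)C(C)(C)C)[C@@H](O[Si](CC)(CC)CC)C(O)C(=C)C(=O)OC)cc1 | intermediate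
19 | methyl (2Z,4S,5S)-2-(bromomethyl)-5-(TBSO)-5-{(2S)-5-[(2R,3S)-3-(TBSO)-4-(PMBO)butan-2-yl]-2-methyl-3-oxo-2,3-dihydrofuran-2-yl}-4-(TESO)pent-2-enoate | COc1ccc(COC[C@@H](O[Si](C)(C)C(C)(C)C)[C@@H](C)C2=CC(=O)[C@@](C)(O2)[C@@H](O[Si](C)(C)C(C)(C)C)[C@@H](O[Si](CC)(CC)CC)/C=C(\CBr)C(=O)OC)cc1 | intermediate
20 | methyl (2Z,4S,5S)-2-(bromomethyl)-5-(TBSO)-5-{(2S)-5-[(2R,3S)-3-(TBSO)-4-hydroxybutan-2-yl]-2-methyl-3-oxo-2,3-dihydrofuran-2-yl}-4-(TESO)pent-2-enoate | OC[C@@H](O[Si](C)(C)C(C)(C)C)[C@@H](C)C1=CC(=O)[C@@](C)(O1)[C@@H](O[Si](C)(C)C(C)(C)C)[C@@H](O[Si](CC)(CC)CC)/C=C(\CBr)C(=O)OC | intermediate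
21 | methyl (2Z,4S,5S)-2-(bromomethyl)-5-(TBSO)-5-{(2S)-5-[(2R,3S)-3-(TBSO)-4-oxobutan-2-yl]-2-methyl-3-oxo-2,3-dihydrofuran-2-yl}-4-(TESO)pent-2-enoate | O=C[C@@H](O[Si](C)(C)C(C)(C)C)[C@@H](C)C1=CC(=O)[C@@](C)(O1)[C@@H](O[Si](C)(C)C(C)(C)C)[C@@H](O[Si](CC)(CC)CC)/C=C(\CBr)C(=O)OC | intermediate
22 | methyl (4R,5S,6S,7S,8S,9S,10S)-5,9-bis(TBSO)-6-hydroxy-8-(TESO)-1-oxo-3,10-epoxygermacra-2,11(13)-dien-12-oate | CC[Si](CC)(CC)O[C@H]1[C@@H](C(=C)C(=O)OC)[C@H](O)[C@@H](O[Si](C)(C)C(C)(C)C)[C@@H](C)C2=CC(=O)[C@@](C)(O2)[C@H]1O[Si](C)(C)C(C)(C)C | intermediate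
23 | (4R,5S,6S,7S,8S,9S,10S)-5,9-bis(TBSO)-8-(TESO)-1-oxo-3,10-epoxygermacra-2,11(13)-dien-12,6-olide | CC[Si](CC)(CC)O[C@H]1[C@@H]2[C@H](OC(=O)C2=C)[C@@H](O[Si](C)(C)C(C)(C)C)[C@@H](C)C2=CC(=O)[C@@](C)(O2)[C@H]1O[Si](C)(C)C(C)(C)C | intermediate
24 | (4R,5S,6S,7R,8S,9S,10S)-5,9-bis(TBSO)-8-hydroxy-1-oxo-3,10-epoxygermacra-2,11(13)-dien-12,6-olide | O[C@H]1[C@@H]2[C@H](OC(=O)C2=C)[C@@H](O[Si](C)(C)C(C)(C)C)[C@@H](C)C2=CC(=O)[C@@](C)(O2)[C@H]1O[Si](C)(C)C(C)(C)C | intermediate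
25 | (4R,5S,6S,7S,8S,9S,10S)-8-(angeloyloxy)-5,9-bis(TBSO)-1-oxo-3,10-epoxygermacra-2,11(13)-dien-12,6-olide | C/C=C(/C)C(=O)O[C@H]1[C@@H]2[C@H](OC(=O)C2=C)[C@@H](O[Si](C)(C)C(C)(C)C)[C@@H](C)C2=CC(=O)[C@@](C)(O2)[C@H]1O[Si](C)(C)C(C)(C)C | intermediate
26 | (4R,5S,6S,7S,8S,9S,10S,11R)-8-(angeloyloxy)-5,9-bis(TBSO)-11,13-epoxy-1-oxo-3,10-epoxygermacr-2-en-12,6-olide | C/C=C(/C)C(=O)O[C@H]1[C@@H]2[C@H](OC(=O)[C@]23CO3)[C@@H](O[Si](C)(C)C(C)(C)C)[C@@H](C)C2=CC(=O)[C@@](C)(O2)[C@H]1O[Si](C)(C)C(C)(C)C | intermediate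
27 | (4R,5S,6S,7S,8S,9S,10S,11S)-8-(angeloyloxy)-5,9-bis(TBSO)-13-chloro-11-hydroxy-1-oxo-3,10-epoxygermacr-2-en-12,6-olide | C/C=C(/C)C(=O)O[C@H]1[C@@H]2[C@H](OC(=O)[C@]2(O)CCl)[C@@H](O[Si](C)(C)C(C)(C)C)[C@@H](C)C2=CC(=O)[C@@](C)(O2)[C@H]1O[Si](C)(C)C(C)(C)C | intermediate
28 | (4R,5S,6S,7S,8S,9S,10S,11S)-8-(angeloyloxy)-13-chloro-5,9,11-trihydroxy-1-oxo-3,10-epoxygermacr-2-en-12,6-olide | C/C=C(/C)C(=O)O[C@H]1[C@@H]2[C@H](OC(=O)[C@]2(O)CCl)[C@@H](O)[C@@H](C)C2=CC(=O)[C@@](C)(O2)[C@H]1O | target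

**Count and risks**
Total steps: 20. Longest linear sequence: 19 steps (steps 1–3 and 5–20 from 1; step 4 prepares diene 7).

Steps most likely to fail:

Step 6 (Proposed new method). The oxygen transfer may show poor facial selectivity, hydride may migrate instead of the acyl carbon, or the migration may not follow the anti course, which would give the wrong C10 configuration. The fallback builds the furanone by known chemistry without any ring contraction; it sets out from aldehyde 5 and comes back at aldehyde 17. Ohira–Bestmann homologation of 5 (dimethyl (1-diazo-2-oxopropyl)phosphonate, K2CO3, MeOH) gives the terminal alkyne F1. Acyl Sonogashira coupling with commercial (S)-2-acetoxypropanoyl chloride (PdCl2(PPh3)2, CuI, Et3N, THF) gives the acetoxy ynone F2. K2CO3 in MeOH removes the acetate and the γ-hydroxy ynone closes 5-endo-dig to the 2-methylfuran-3(2H)-one F3, in which C10 still bears hydrogen and its configuration does not matter. LiN(iPr)2 (THF, −78 °C) forms the 3-furanolate, and its aldol addition to commercial (S)-2,3-O-isopropylideneglyceraldehyde should give the quaternary aldol F4: C8 comes from the chiral pool and C9 from Felkin–Anh attack, while the facial sense at C10 is not secured and an epimer may have to be separated. TBSOTf/2,6-lutidine gives the silyl ether F5; CeCl3·7H2O/oxalic acid in MeCN removes the acetonide to the diol F6; TESCl/imidazole gives the bis(triethylsilyl) ether F7; Swern oxidation, which cleaves and oxidises only the primary triethylsilyl ether, gives 17.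

Step 15. The ten-membered ring may close with the wrong facial selectivity at the C6 aldehyde, because the intrinsic Felkin–Anh preference of the α-silyloxy aldehyde opposes the required C5/C6 syn relationship; oligomerisation or 1,4-elimination of the C8 silyloxy group are further risks. The fallback corrects C6 by forming the lactone C–O bond by substitution instead of acylation; it sets out from 21 and comes back at 23. The ring closure is run with CrCl2 (cat.), Mn and Me3SiCl so that the C6 alkoxide is silylated and does not lactonise, and mild desilylation (K2CO3, MeOH, 0 °C) gives the C6-epimeric hydroxy ester F8. MsCl/Et3N gives the mesylate F9, and heating in DMF lets the ester carbonyl oxygen displace the mesylate with inversion at C6 and loss of the methyl group, which closes the trans-lactone 23.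

Step 17. The hindered C8 hydroxyl may acylate slowly, and forcing conditions may isomerise the angelate to the tiglate. The fallback makes the Z double bond after the ester is in place; it sets out from 24 and comes back at 25. Steglich esterification with 2-[bis(2,2,2-trifluoroethoxy)phosphoryl]propanoic acid (EDC·HCl, DMAP, CH2Cl2) gives the phosphonate ester F10, and Still–Gennari olefination with acetaldehyde (KN(SiMe3)2, 18-crown-6, THF, −78 °C) should give the Z-configured 2-methylbut-2-enoate 25.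

**Further compounds**
F1 | step 6 | (2S,3S)-2-(TBSO)-1-(PMBO)-3-methylpent-4-yne | COc1ccc(COC[C@@H](O[Si](C)(C)C(C)(C)C)[C@@H](C)C#C)cc1
F2 | step 6 | (2S,6S,7S)-7-(TBSO)-8-(PMBO)-6-methyl-3-oxooct-4-yn-2-yl acetate | COc1ccc(COC[C@@H](O[Si](C)(C)C(C)(C)C)[C@@H](C)C#CC(=O)[C@H](C)OC(C)=O)cc1
F3 | step 6 | 5-[(2R,3S)-3-(TBSO)-4-(PMBO)butan-2-yl]-2-methylfuran-3(2H)-one (C2 epimers) | COc1ccc(COC[C@@H](O[Si](C)(C)C(C)(C)C)[C@@H](C)C2=CC(=O)C(C)O2)cc1
F4 | step 6 | (2S)-2-{(S)-[(4S)-2,2-dimethyl-1,3-dioxolan-4-yl](hydroxy)methyl}-5-[(2R,3S)-3-(TBSO)-4-(PMBO)butan-2-yl]-2-methylfuran-3(2H)-one | COc1ccc(COC[C@@H](O[Si](C)(C)C(C)(C)C)[C@@H](C)C2=CC(=O)[C@@](C)(O2)[C@@H](O)[C@@H]3COC(C)(C)O3)cc1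
F5 | step 6 | C9-O-TBS ether of F4 | COc1ccc(COC[C@@H](O[Si](C)(C)C(C)(C)C)[C@@H](C)C2=CC(=O)[C@@](C)(O2)[C@@H](O[Si](C)(C)C(C)(C)C)[C@@H]3COC(C)(C)O3)cc1
F6 | step 6 | (2S)-2-[(1S,2S)-1-(TBSO)-2,3-dihydroxypropyl]-5-[(2R,3S)-3-(TBSO)-4-(PMBO)butan-2-yl]-2-methylfuran-3(2H)-one | COc1ccc(COC[C@@H](O[Si](C)(C)C(C)(C)C)[C@@H](C)C2=CC(=O)[C@@](C)(O2)[C@@H](O[Si](C)(C)C(C)(C)C)[C@@H](O)CO)cc1
F7 | step 6 | (2S)-2-[(1S,2S)-1-(TBSO)-2,3-bis(TESO)propyl]-5-[(2R,3S)-3-(TBSO)-4-(PMBO)butan-2-yl]-2-methylfuran-3(2H)-one | COc1ccc(COC[C@@H](O[Si](C)(C)C(C)(C)C)[C@@H](C)C2=CC(=O)[C@@](C)(O2)[C@@H](O[Si](C)(C)C(C)(C)C)[C@@H](O[Si](CC)(CC)CC)CO[Si](CC)(CC)CC)cc1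
F8 | step 15 | methyl (4R,5S,6R,7S,8S,9S,10S)-5,9-bis(TBSO)-6-hydroxy-8-(TESO)-1-oxo-3,10-epoxygermacra-2,11(13)-dien-12-oate (C6 epimer of 22) | CC[Si](CC)(CC)O[C@H]1[C@@H](C(=C)C(=O)OC)[C@@H](O)[C@@H](O[Si](C)(C)C(C)(C)C)[C@@H](C)C2=CC(=O)[C@@](C)(O2)[C@H]1O[Si](C)(C)C(C)(C)C
F9 | step 15 | C6-O-methanesulfonate of F8 | CC[Si](CC)(CC)O[C@H]1[C@@H](C(=C)C(=O)OC)[C@@H](OS(C)(=O)=O)[C@@H](O[Si](C)(C)C(C)(C)C)[C@@H](C)C2=CC(=O)[C@@](C)(O2)[C@H]1O[Si](C)(C)C(C)(C)C
F10 | step 17 | C8-O-{2-[bis(2,2,2-trifluoroethoxy)phosphoryl]propanoyl} ester of 24 (epimers at the phosphonate α-carbon) | CC(C(=O)O[C@H]1[C@@H]2[C@H](OC(=O)C2=C)[C@@H](O[Si](C)(C)C(C)(C)C)[C@@H](C)C2=CC(=O)[C@@](C)(O2)[C@H]1O[Si](C)(C)C(C)(C)C)P(=O)(OCC(F)(F)F)OCC(F)(F)F
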